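**Retrosynthetic overview**
1. The target comes from its 5-O-methyl-3'-O-benzyl ether. One final BCl3 operation removes the peri 5-O-methyl group and the benzyl group.
2. That flavonol comes from an o-hydroxyaryl ynone by the new step: gold-catalysed 6-endo oxyboration (forms O1–C2 and C3–B), then C–B to C–OH oxidation in the same flask.
3. The ynone comes from an A-ring salicylaldehyde and a B-ring arylacetylene. The C3–C4 bond is made by acetylide addition, followed by MnO2 oxidation.
4. The A-ring aldehyde comes from 3,4,5-trimethoxyphenol (ortho-formylation, bromination, Cu methoxylation). The B-ring alkyne comes from 3-hydroxy-4,5-dimethoxybenzaldehyde (benzylation, Ohira–Bestmann).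
5. Ring order: rings A and B are bought as benzenes. Ring C (the pyranone) is the only ring formed, in step 8.

Assumption: the target is a planar, achiral flavonol with no stereocentre, so "single enantiomer" needs no stereocontrol; the only stereocentre on the route (the carbinol carbon of 9) is made racemic and erased in step 7.

**Step 1**
Reactants: 1 3,4,5-trimethoxyphenol
Product: 2 2-hydroxy-4,5,6-trimethoxybenzaldehyde
Conditions: MgCl2, Et3N, (CH2O)n, MeCN, reflux; then 1 M HCl
Reagents that add atoms: paraformaldehyde (reacts as formaldehyde) C=O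
Why: Casnati–Skattebøl ortho-formylation, in which the magnesium phenolate delivers formaldehyde only to an ortho carbon (the two ortho positions of 1 are equivalent) and a second formaldehyde oxidises the salicyl alcoholate to the aldehyde by hydride transfer.

**Step 2**
Reactants: 2 2-hydroxy-4,5,6-trimethoxybenzaldehyde
Product: 3 3-bromo-2-hydroxy-4,5,6-trimethoxybenzaldehyde
Conditions: NBS (1.0 equiv), MeCN, 0 °C to rt
Reagents that add atoms: N-bromosuccinimide O=C1CCC(=O)N1Br
Why: Electrophilic aromatic bromination, where the single remaining ring C–H lies ortho to the phenol OH and to an OMe, so one equivalent of NBS reacts there and leaves the aldehyde alone.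

**Step 3**
Reactants: 3 3-bromo-2-hydroxy-4,5,6-trimethoxybenzaldehyde
Product: 4 2-hydroxy-3,4,5,6-tetramethoxybenzaldehyde
Conditions: NaOMe (5 equiv), CuBr (20 mol %), DMF/MeOH, 110 °C; then 1 M HCl
Reagents that add atoms: sodium methoxide C[O-].[Na+]
Why: Copper-catalysed Ullmann-type methoxylation of an o-bromophenolate, the reaction type that converts 5-bromovanillin into syringaldehyde; the non-enolisable aldehyde is deactivated as part of the phenolate and survives.

**Step 4**
Reactants: 5 3-hydroxy-4,5-dimethoxybenzaldehyde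
Product: 6 3-(benzyloxy)-4,5-dimethoxybenzaldehyde
Conditions: BnBr, K2CO3, DMF, 50 °C
Reagents that add atoms: benzyl bromide BrCc1ccccc1
Why: Williamson ether synthesis on the only acidic OH; the benzyl ether tolerates base, organolithium, MnO2, the boron/gold step and peroxide.

**Step 5**
Reactants: 6 3-(benzyloxy)-4,5-dimethoxybenzaldehyde
Product: 7 1-(benzyloxy)-5-ethynyl-2,3-dimethoxybenzene
Conditions: dimethyl (1-diazo-2-oxopropyl)phosphonate, K2CO3, MeOH, rt
Reagents that add atoms: dimethyl (1-diazo-2-oxopropyl)phosphonate CC(=O)C(=[N+]=[N-])P(=O)(OC)OC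
Why: Ohira–Bestmann (Seyferth–Gilbert) homologation, in which methanolysis frees the diazomethylphosphonate anion and olefination, N2 loss and a 1,2-H shift give the terminal alkyne under conditions harmless to aryl ethers.

**Step 6**
Reactants: 4 2-hydroxy-3,4,5,6-tetramethoxybenzaldehyde; 7 1-(benzyloxy)-5-ethynyl-2,3-dimethoxybenzene
Product: 9 rac-3-[3-(benzyloxy)-4,5-dimethoxyphenyl]-1-(2-hydroxy-3,4,5,6-tetramethoxyphenyl)prop-2-yn-1-ol, via lithium acetylide 8 (not isolated)
Conditions: 7 (2.2 equiv), n-BuLi (2.1 equiv), THF, −78 °C; then 4, −78 to 0 °C; sat. aq NH4Cl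
Reagents that add atoms: n-butyllithium [Li]CCCC (gives only the Li of 8; no atom of it stays in 9)
Why: 1,2-addition of a lithium acetylide to an unprotected salicylaldehyde, where the first equivalent of 8 only deprotonates the phenol (returning 7, which is recovered) and the second adds to the CHO; the carbinol centre is formed racemic on purpose because step 7 erases it.

**Step 7**
Reactants: 9 rac-3-[3-(benzyloxy)-4,5-dimethoxyphenyl]-1-(2-hydroxy-3,4,5,6-tetramethoxyphenyl)prop-2-yn-1-ol
Product: 10 3-[3-(benzyloxy)-4,5-dimethoxyphenyl]-1-(2-hydroxy-3,4,5,6-tetramethoxyphenyl)prop-2-yn-1-one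
Conditions: activated MnO2 (15 equiv), CH2Cl2, rt
Reagents that add atoms: none
Why: MnO2 oxidation is selective for the doubly activated (benzylic and propargylic) alcohol, and the neutral, aprotic medium leaves the fully substituted phenol, the ethers and the uncyclised ynone intact.

**Step 8**
Reactants: 10 3-[3-(benzyloxy)-4,5-dimethoxyphenyl]-1-(2-hydroxy-3,4,5,6-tetramethoxyphenyl)prop-2-yn-1-one
Product: 14 2-[3-(benzyloxy)-4,5-dimethoxyphenyl]-3-hydroxy-5,6,7,8-tetramethoxy-4H-chromen-4-one, via sodium phenolate 11 (not isolated), via aryl catechol borate 12 (not isolated), via 3-borylflavone 13 (not isolated)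
Conditions: NaHMDS (1.0 equiv), toluene, −78 °C; ClBcat (1.05 equiv), −78 °C to rt, volatiles removed in vacuo; IPrAuO2CCF3 (5 mol %, preformed, silver-free), NaO2CCF3 (20 mol %), toluene, 50 °C; then 30% H2O2, aq NaHCO3, THF, 0 °C
Reagents that add atoms: hydrogen peroxide OO (the O of the 3-OH in 14); B-chlorocatecholborane ClB1Oc2ccccc2O1 (the Bcat group of 12 and 13 only); sodium hexamethyldisilazide C[Si](C)(C)[N-][Si](C)(C)C.[Na+] (the Na of 11 only)
Why: Proposed new method: a hydroxylative flavone annulation by 6-endo oxyboration of an o-hydroxyaryl ynone, in which the phenol is stored as a B–O bond (12) so that no proton source is present, IPrAu+ π-activates the alkyne, and the aryloxy oxygen attacks anti at the β-carbon (future C2), which is the electrophilic terminus because of the ynone carbonyl (further polarised by the Lewis-acidic boron) and the 4-alkoxyaryl group; this closes ring C and leaves a C3-vinylgold plus catB–O2CCF3, and because C3 is the nucleophilic carbon of a 4-pyranone the Au-to-B transmetalation gives 13 and returns the catalyst, after which peroxide converts C3–B into C3–OH (flavonols tolerate alkaline H2O2, as Algar–Flynn–Oyamada conditions show); the closest known reaction types are the gold(I)-catalysed oxyboration of 2-alkynylphenols to 3-borylbenzofurans and the gold-catalysed 6-endo alkoxyhalogenation of β-hydroxy ynones, neither shown for ynones giving 3-borylchromones or flavonols.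

**Step 9**
Reactants: 14 2-[3-(benzyloxy)-4,5-dimethoxyphenyl]-3-hydroxy-5,6,7,8-tetramethoxy-4H-chromen-4-one
Product: 15 3,5-dihydroxy-2-(3-hydroxy-4,5-dimethoxyphenyl)-6,7,8-trimethoxy-4H-chromen-4-one (3-demethyldigicitrin)
Conditions: BCl3 (6 equiv), C6HMe5 (3 equiv), CH2Cl2, −78 °C then 0 °C; MeOH, then 1 M HCl/THF
Reagents that add atoms: none
Why: Lewis-acid ether cleavage, in which BCl3 with pentamethylbenzene as a non-basic benzyl-cation trap removes the aryl benzyl ether at −78 °C and, on warming to 0 °C, boron chelated between C4=O and O5 cleaves only the peri 5-OMe (chelation-controlled demethylation) while the five non-chelating OMe groups stay.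

**Compound list**
1 | 3,4,5-trimethoxyphenol | COc1cc(O)cc(OC)c1OC | starting material
2 | 2-hydroxy-4,5,6-trimethoxybenzaldehyde | O=Cc1c(O)cc(OC)c(OC)c1OC | intermediate
3 | 3-bromo-2-hydroxy-4,5,6-trimethoxybenzaldehyde | O=Cc1c(O)c(Br)c(OC)c(OC)c1OC | intermediate
4 | 2-hydroxy-3,4,5,6-tetramethoxybenzaldehyde | O=Cc1c(O)c(OC)c(OC)c(OC)c1OC | intermediate
5 | 3-hydroxy-4,5-dimethoxybenzaldehyde | O=Cc1cc(O)c(OC)c(OC)c1 | starting material
6 | 3-(benzyloxy)-4,5-dimethoxybenzaldehyde | O=Cc1cc(OCc2ccccc2)c(OC)c(OC)c1 | intermediate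
7 | 1-(benzyloxy)-5-ethynyl-2,3-dimethoxybenzene | C#Cc1cc(OCc2ccccc2)c(OC)c(OC)c1 | intermediate
8 | lithium acetylide of 7 (not isolated) | [Li]C#Cc1cc(OCc2ccccc2)c(OC)c(OC)c1 | intermediate
9 | rac-3-[3-(benzyloxy)-4,5-dimethoxyphenyl]-1-(2-hydroxy-3,4,5,6-tetramethoxyphenyl)prop-2-yn-1-ol (racemic) | OC(C#Cc1cc(OCc2ccccc2)c(OC)c(OC)c1)c1c(O)c(OC)c(OC)c(OC)c1OC | intermediate
10 | 3-[3-(benzyloxy)-4,5-dimethoxyphenyl]-1-(2-hydroxy-3,4,5,6-tetramethoxyphenyl)prop-2-yn-1-one | O=C(C#Cc1cc(OCc2ccccc2)c(OC)c(OC)c1)c1c(O)c(OC)c(OC)c(OC)c1OC | intermediate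
11 | sodium 2-{3-[3-(benzyloxy)-4,5-dimethoxyphenyl]prop-2-ynoyl}-3,4,5,6-tetramethoxyphenolate (not isolated) | [Na+].[O-]c1c(OC)c(OC)c(OC)c(OC)c1C(=O)C#Cc1cc(OCc2ccccc2)c(OC)c(OC)c1 | intermediate
12 | 1-[2-(1,3,2-benzodioxaborol-2-yloxy)-3,4,5,6-tetramethoxyphenyl]-3-[3-(benzyloxy)-4,5-dimethoxyphenyl]prop-2-yn-1-one (not isolated) | O=C(C#Cc1cc(OCc2ccccc2)c(OC)c(OC)c1)c1c(OB2Oc3ccccc3O2)c(OC)c(OC)c(OC)c1OC | intermediate
13 | 3-(1,3,2-benzodioxaborol-2-yl)-2-[3-(benzyloxy)-4,5-dimethoxyphenyl]-5,6,7,8-tetramethoxy-4H-chromen-4-one (not isolated) | O=c1c(B2Oc3ccccc3O2)c(-c2cc(OCc3ccccc3)c(OC)c(OC)c2)oc2c(OC)c(OC)c(OC)c(OC)c12 | intermediate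
14 | 2-[3-(benzyloxy)-4,5-dimethoxyphenyl]-3-hydroxy-5,6,7,8-tetramethoxy-4H-chromen-4-one | O=c1c(O)c(-c2cc(OCc3ccccc3)c(OC)c(OC)c2)oc2c(OC)c(OC)c(OC)c(OC)c12 | intermediate
15 | 3,5-dihydroxy-2-(3-hydroxy-4,5-dimethoxyphenyl)-6,7,8-trimethoxy-4H-chromen-4-one (3-demethyldigicitrin, achiral) | COc1cc(-c2oc3c(OC)c(OC)c(OC)c(O)c3c(=O)c2O)cc(O)c1OC | target

**Total step count:** 9. **Longest linear sequence:** 7 (steps 1, 2, 3, 6, 7, 8, 9).

**Three steps most likely to fail**

**Step 8 (proposed new step).**
- The ring could close 5-exo to an aurone-type vinylboronate. Silver is excluded for this reason.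
- Protodeauration could give the plain flavone.
- The phenolate could cyclise before it is borylated.
- One feature lowers the risk. If the neighbouring OMe oxygen closes the ring instead of the boryloxy oxygen, the pseudo-symmetric A ring still gives the same substitution pattern after step 9.
- The fallback uses known chemistry only, sets out from 10 and comes back at 14. Ynone 10 is closed by the established 6-endo cyclisation of o-alkynoylphenols (DMAP 20 mol %, DMF, rt to 40 °C, or TfOH in CH2Cl2). This gives the plain flavone 2-[3-(benzyloxy)-4,5-dimethoxyphenyl]-5,6,7,8-tetramethoxy-4H-chromen-4-one F1. Epoxidation with dimethyldioxirane (acetone/CH2Cl2, 0 °C) then gives racemic 1a-[3-(benzyloxy)-4,5-dimethoxyphenyl]-3,4,5,6-tetramethoxy-1a,7a-dihydro-7H-oxireno[2,3-b]chromen-7-one F2. Catalytic p-TsOH opens and tautomerises it to 14.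

**Step 7.**
- The electron-rich free phenol could be over-oxidised.
- The ynone could cyclise on the MnO2 surface.
- The fallback masks the phenol before oxidation. It sets out from 9 and comes back at 10.
- MOMCl (1.1 equiv) with K2CO3 in acetone at rt alkylates only the phenolate. This gives racemic 3-[3-(benzyloxy)-4,5-dimethoxyphenyl]-1-[2,3,4,5-tetramethoxy-6-(methoxymethoxy)phenyl]prop-2-yn-1-ol F3.
- Dess–Martin periodinane with NaHCO3 in CH2Cl2 then gives 3-[3-(benzyloxy)-4,5-dimethoxyphenyl]-1-[2,3,4,5-tetramethoxy-6-(methoxymethoxy)phenyl]prop-2-yn-1-one F4.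
- Brief TFA/CH2Cl2 at 0 °C with aqueous work-up unmasks the ortho-acyl MOM ether to 10.

**Step 9.**
- The 4'-OMe next to the freed 3'-O-boron group, or the 6-OMe next to O5, could also be cleaved.
- Benzyl could be transferred to a ring carbon.
- The fallback separates the two cleavages into mechanistically orthogonal steps. It sets out from 14 and comes back at 15.
- Hydrogenolysis (H2 1 atm, 10% Pd/C, EtOAc/MeOH) removes only the benzyl group. This gives 3-hydroxy-2-(3-hydroxy-4,5-dimethoxyphenyl)-5,6,7,8-tetramethoxy-4H-chromen-4-one F5.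
- AlCl3 in MeCN at 60 °C, followed by dilute HCl, cleaves only the 5-OMe through the aluminium 4-keto-5-oxy chelate. This is a well-used selective demethylation of polymethoxyflavones, and it gives 15.

**Further compounds**
F1 | step 8 | 2-[3-(benzyloxy)-4,5-dimethoxyphenyl]-5,6,7,8-tetramethoxy-4H-chromen-4-one | O=c1cc(-c2cc(OCc3ccccc3)c(OC)c(OC)c2)oc2c(OC)c(OC)c(OC)c(OC)c12
F2 | step 8 | racemic 1a-[3-(benzyloxy)-4,5-dimethoxyphenyl]-3,4,5,6-tetramethoxy-1a,7a-dihydro-7H-oxireno[2,3-b]chromen-7-one | O=C1C2OC2(c2cc(OCc3ccccc3)c(OC)c(OC)c2)Oc2c(OC)c(OC)c(OC)c(OC)c12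
F3 | step 7 | racemic 3-[3-(benzyloxy)-4,5-dimethoxyphenyl]-1-[2,3,4,5-tetramethoxy-6-(methoxymethoxy)phenyl]prop-2-yn-1-ol | OC(C#Cc1cc(OCc2ccccc2)c(OC)c(OC)c1)c1c(OCOC)c(OC)c(OC)c(OC)c1OC
F4 | step 7 | 3-[3-(benzyloxy)-4,5-dimethoxyphenyl]-1-[2,3,4,5-tetramethoxy-6-(methoxymethoxy)phenyl]prop-2-yn-1-one | O=C(C#Cc1cc(OCc2ccccc2)c(OC)c(OC)c1)c1c(OCOC)c(OC)c(OC)c(OC)c1OC
F5 | step 9 | 3-hydroxy-2-(3-hydroxy-4,5-dimethoxyphenyl)-5,6,7,8-tetramethoxy-4H-chromen-4-one | O=c1c(O)c(-c2cc(O)c(OC)c(OC)c2)oc2c(OC)c(OC)c(OC)c(OC)c12
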